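**Assumptions:** The target SMILES has no stereocentre, stereogenic double bond or axis. The molecule is achiral, so there is no enantiomer to control. The target is taken as drawn, as the free hydrogen sulfate. Salt 9 is the practical storage form.

## Retrosynthetic overview
1. Target 10 comes from Bu4N+ salt 9, and 9 comes from 8. Only the counter-ion and two B-ring benzyl ethers are removed at the end.
2. The key disconnection is C6–OH. Compound 8 comes from 6 by a 5-OH-tethered IBX C6–H oxygenation (via 5,6-quinone 7), run on a luteolin core that already carries the 7-sulfate. The 6-OH and 7-OH therefore never compete for sulfation, and the sulfate also protects the 7-OH.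
3. Compound 6 comes from 5 by 7-O-sulfation. The only other free OH is the chelated 5-OH.
4. Compound 5 comes from phloroglucinol 4 and aroylacetate 3 by a one-pot thermal Mentzer (aroylketene) annulation that forms C4–C4a and O1–C2. Compound 3 comes from acid 1 and malonate half-ester 2.
5. Rings A and B are bought as arenes. Ring C (the pyranone) is the only ring formed, in step 2.

## Route

**Step 1**
Reactants: 1, 3,4-bis(benzyloxy)benzoic acid; 2, potassium ethyl malonate
Product: 3, ethyl 3-[3,4-bis(benzyloxy)phenyl]-3-oxopropanoate
Conditions: 1, CDI (1.1 equiv), THF, rt, 1 h; then add to 2 (1.5 equiv), MgCl2, Et3N, MeCN, rt to 40 °C, 16 h; 1 M HCl work-up (–CO2)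
Reagents that add atoms: potassium ethyl malonate (compound 2), CCOC(=O)CC(=O)[O-].[K+] (delivers CH2CO2Et; its CO2 is lost)
Why: This is a Masamune–Brooks C-acylation of the magnesium malonate half-ester enolate by the acyl imidazolide, followed by decarboxylation, and the benzyl ethers are inert to these near-neutral conditions.

**Step 2**
Reactants: 3, the β-ketoester; 4, phloroglucinol (benzene-1,3,5-triol, anhydrous)
Product: 5, 2-[3,4-bis(benzyloxy)phenyl]-5,7-dihydroxy-4H-chromen-4-one (3',4'-di-O-benzylluteolin)
Conditions: 4 (1 equiv), 3 (1.5 equiv), neat, microwave, 240 °C, 5–10 min, N2 sweep (–EtOH, –H2O); triturate with Et2O/MeOH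
Reagents that add atoms: none (all atoms come from 3 and 4)
Why: In this Mentzer pyrone synthesis, thermal loss of EtOH gives an aroylketene that acylates phloroglucinol, and the resulting o-hydroxyaryl β-diketone cyclodehydrates to the flavone; the C3 symmetry of 4 allows only one regioisomer, the acid-free medium avoids the Pechmann coumarin, and aryl benzyl ethers tolerate minutes at 240 °C.

**Step 3**
Reactants: 5
Product: 6, tetrabutylammonium 2-[3,4-bis(benzyloxy)phenyl]-5-hydroxy-4-oxo-4H-chromen-7-yl sulfate
Conditions: SO3·pyridine (2 equiv), pyridine, 0 °C to rt, 12 h; then aq Bu4NOH to pH 7–8; extract with CH2Cl2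
Reagents that add atoms: SO3·pyridine, [O-]S(=O)(=O)[n+]1ccccc1 (delivers SO3); tetrabutylammonium hydroxide, CCCC[N+](CCCC)(CCCC)CCCC.[OH-] (counter-ion)
Why: In this SO3–amine O-sulfation the 7-OH (a vinylogous acid) reacts while the 5-OH is locked in its hydrogen bond to C4=O; the group is carried as the lipophilic monoester anion because a sulfate diester or fluorosulfate would later cyclise onto the new 6-OH to give a 6,7-cyclic sulfate.

**Step 4 (key step)**
Reactants: 6
Product: 7, tetrabutylammonium 2-[3,4-bis(benzyloxy)phenyl]-4,5,6-trioxo-5,6-dihydro-4H-chromen-7-yl sulfate (the flavone-5,6-quinone; not isolated)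
Conditions: IBX (2 equiv), dry DMF, 3 Å MS, dark, rt to 45 °C, followed by the red quinone colour and LC-MS
Reagents that add atoms: IBX, O=C1OI(=O)(O)c2ccccc12 (delivers the C6 oxygen)
Why: Proposed new method: the closest known reaction is IBX ortho-oxygenation of phenols to o-quinones, which is established for monohydroxyflavones, and what is new is its use on a chelated 5-OH bearing a meta sulfate monoester; the only free phenol (5-OH) exchanges onto I(V), with sieves pulling the equilibrium, and the tethered oxygen can reach only C6, because C4a is quaternary and acyl-bearing and C8 is para and out of reach, while C6 is activated by O5, O7 and O1 and is meta to the acyl group; collapse of the I(III) catecholate then gives the quinone, and the sulfate anion, benzyl ethers and enone are not oxidised below about 60 °C.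

**Step 5 (same pot as step 4)**
Reactants: 7
Product: 8, tetrabutylammonium 2-[3,4-bis(benzyloxy)phenyl]-5,6-dihydroxy-4-oxo-4H-chromen-7-yl sulfate
Conditions: cool to 0 °C; aq Na2S2O4 (5 equiv), pH 7 phosphate buffer, 10 min, argon; extract with CH2Cl2; purify on Sephadex LH-20 (MeOH)
Reagents that add atoms: none (2 H only)
Why: This is the standard dithionite reductive work-up of an IBX oxygenation, in which two-electron reduction of the o-quinone to the catechol is faster than water addition at C7 or C8, and it does not touch the sulfate monoester, the benzyl ethers or the pyranone.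

**Step 6**
Reactants: 8
Product: 9, tetrabutylammonium 2-(3,4-dihydroxyphenyl)-5,6-dihydroxy-4-oxo-4H-chromen-7-yl sulfate
Conditions: H2 (1 atm), 10% Pd/C, degassed MeOH–THF 1:1, rt, 2–4 h; filter under argon
Reagents that add atoms: none
Why: Catalytic hydrogenolysis cleaves both aryl benzyl ethers, aryl sulfate salts and the flavone C2=C3 bond are inert at 1 atm and rt, and the neutral, oxygen-free medium protects the new catechol and pyrogallol-type units.

**Step 7**
Reactants: 9
Product: 10, 6-hydroxyluteolin 7-sulfate [2-(3,4-dihydroxyphenyl)-5,6-dihydroxy-4-oxo-4H-chromen-7-yl hydrogen sulfate]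
Conditions: Dowex 50W-X8 (H+ form), H2O–MeOH, 0–4 °C, short column; lyophilise at once; store at –20 °C
Reagents that add atoms: none (Bu4N+ is exchanged for H+)
Why: In this strong-acid cation exchange the resin retains Bu4N+ and releases the hydrogen sulfate, while low temperature and short contact time suppress acid-catalysed solvolysis of the S–O(aryl) bond.

## Compound list
1 | 3,4-bis(benzyloxy)benzoic acid | O=C(O)c1ccc(OCc2ccccc2)c(OCc2ccccc2)c1 | starting material
2 | potassium ethyl malonate | CCOC(=O)CC(=O)[O-].[K+] | starting material
3 | ethyl 3-[3,4-bis(benzyloxy)phenyl]-3-oxopropanoate | CCOC(=O)CC(=O)c1ccc(OCc2ccccc2)c(OCc2ccccc2)c1 | intermediate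
4 | phloroglucinol | Oc1cc(O)cc(O)c1 | starting material
5 | 3',4'-di-O-benzylluteolin | O=c1cc(-c2ccc(OCc3ccccc3)c(OCc3ccccc3)c2)oc2cc(O)cc(O)c12 | intermediate
6 | Bu4N+ 3',4'-di-O-benzylluteolin 7-sulfate | CCCC[N+](CCCC)(CCCC)CCCC.O=c1cc(-c2ccc(OCc3ccccc3)c(OCc3ccccc3)c2)oc2cc(OS(=O)(=O)[O-])cc(O)c12 | intermediate
7 | Bu4N+ flavone-5,6-quinone 7-sulfate (B ring dibenzyl) | CCCC[N+](CCCC)(CCCC)CCCC.O=C1C=C(c2ccc(OCc3ccccc3)c(OCc3ccccc3)c2)OC2=C1C(=O)C(=O)C(OS(=O)(=O)[O-])=C2 | intermediate (not isolated)
8 | Bu4N+ 3',4'-di-O-benzyl-6-hydroxyluteolin 7-sulfate | CCCC[N+](CCCC)(CCCC)CCCC.O=c1cc(-c2ccc(OCc3ccccc3)c(OCc3ccccc3)c2)oc2cc(OS(=O)(=O)[O-])c(O)c(O)c12 | intermediate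
9 | Bu4N+ 6-hydroxyluteolin 7-sulfate | CCCC[N+](CCCC)(CCCC)CCCC.O=c1cc(-c2ccc(O)c(O)c2)oc2cc(OS(=O)(=O)[O-])c(O)c(O)c12 | intermediate
10 | 6-hydroxyluteolin 7-sulfate (achiral) | O=c1cc(-c2ccc(O)c(O)c2)oc2cc(OS(=O)(=O)O)c(O)c(O)c12 | target

## Summary
Total step count: 7. Steps 4 and 5 share one pot, so there are 6 operations.
Longest linear sequence: 7, fully linear from compound 1.

**Steps most likely to fail**
1. **Step 4.**
   - Risk: the chelated, only moderately electron-rich 5-OH may not engage IBX. Quinone 7 may also lose sulfate by addition–elimination of water at C7.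
   - Fallback: give up the O-tethered delivery and the quinone altogether. Carry out a 5-OH-directed electrophilic C6 iodination of 6 (BnMe3N+ ICl2–, CaCO3, CH2Cl2–MeOH). Follow with Miyaura borylation (B2pin2, Pd(dppf)Cl2, KOAc) and NaBO3 oxidation, which converts C–I to C–B to C–OH and gives the same compound 8.
2. **Step 2.**
   - Risk: at 240 °C the benzyl groups may transfer to phloroglucinol, 4-arylcoumarin may form, or conversion may be low.
   - Fallback: build ring C from different bonds by a Pd-catalysed carbonylative Sonogashira/6-endo annulation. Combine 2-iodo-3,5-bis(methoxymethoxy)phenol, 4-ethynyl-1,2-bis(benzyloxy)benzene and CO (1 atm) with PdCl2(PPh3)2 in Et2NH, so that C4 comes from CO. Mild acidic removal of the MOM groups then gives 5.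
3. **Step 7.**
   - Risk: the free aryl hydrogen sulfate may hydrolyse autocatalytically on the resin or during drying.
   - Fallback: avoid the solid acid and use a precipitation-driven metathesis. Convert 9 to its barium salt (Ba(OAc)2, MeOH). Liberate the acid at 0 °C with exactly one equivalent of H+ from dilute H2SO4, remove BaSO4 by centrifugation, and freeze-dry or use the cold solution directly.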